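The readings were computed with made-up constants.

A rate at most first order in D cannot rise by a larger factor than the charge of D, so, taking the rate of making Q to be such a rate, my upper bounds are 2 for the doubled charge and 5.00 for 500 µM.

| flask | L | Z | G | D | remark |
|---|---|---|---|---|---|
| ash | 20 mM | 20 mM | 6.2 mM (held) | 140 µM | run made earlier |
| birch | 20 mM | 20 mM | 6.2 mM (held) | 220 µM | run made earlier |
| flask | 20 mM | 20 mM | 6.2 mM (held) | 100 µM |  |

| run | time / h | Q / % | L / % |
|---|---|---|---|
| ash | 0.500 | 5.0 | 46.4 |
| ash | 1.00 | 8.2 | 39.8 |
| ash | 1.33 | 10.5 | 38.7 |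
| ash | 2.00 | 19.7 | 31.5 |
| ash | 2.50 | 21.2 | 27.7 |
| ash | 3.00 | 26.0 | 24.9 |
| birch | 0.500 | 5.7 | 44.1 |
| birch | 1.00 | 13.4 | 38.6 |
| birch | 1.33 | 16.1 | 33.1 |
| birch | 2.00 | 22.0 | 27.5 |
| birch | 2.50 | 27.9 | 22.3 |
| birch | 3.00 | 31.1 | 17.1 |

(scatter of a reading: 1 percentage point)

- D is single-handed; L and Z are mirror images of each other, charged as a racemate, each of them at the stated concentration
- the numbers in the tables scatter with a standard deviation of 1 percentage point
- at the start none of G is in solution

* factor on the rate of making Q when 30 % of the L and Z together are converted if D is charged twice over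
* factor on the rate when 30 % of the L and Z together are converted if D is charged at 500 µM instead

The ash run has Q plus L lost at 51.1 % after 3.00 h, and the birch run reaches that progress at 2.30 h by interpolation. So 1.57 times the D reads as 1.31 times the rate, a smaller factor than the rise in charge, with 1 percentage point of scatter on each reading.

I take G to be a reactant that must first enter solution and then reacts at D, so I add two times in series: a fixed uptake time and a catalyst time that falls inversely with [D]. The catalyst share is the catalyst time's part of that sum. A rise in [D] multiplies the rate by the reciprocal of the uptake part plus the catalyst share divided by the rise. The two runs give a share of 0.644 at 140 µM. In this picture the share grows as [D] falls, so using it unchanged gives lower bounds of 1.48 and 2.06. Scaling the share's odds to 100 µM gives a catalyst share of 0.717, which tightens my values to 1.56 and 2.35.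

The forecast, on “an order near 0.6 ± 0.1”, gives 1.45, below my lower bound, and 2.3, inside the bracket.

The flask gives 1.76 and 3.18, both higher than my tightened values and inside the bracket.

    J + D + L → D + Q (k = 185 M⁻² s⁻¹)
    J + D + Z → D + X (k = 17.5 M⁻² s⁻¹)
    D ⇌ E (K = 0.899, k = 1.46 × 10⁻⁴ s⁻¹)
    G ⇌ J, rate k4*(csat - [J]) (kL = 6.35 × 10⁻⁴ s⁻¹)

Read back from 1.76, the catalyst share at 100 µM is 0.865, larger than my 0.717, and carried to 500 µM it gives 3.24 against the simulated 3.18. In the flask, D falls from 83.0 % at 0.400 h to 57.8 % at 2.00 h as E forms, while J climbs from 3.04 mM to 4.76 mM. At 4.00 h J stands at 5.20 mM, 83.8 % of saturation, with Q at 25.3 %, and at 40.0 h L is down to 0.0134 % while X has reached 27.0 %.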